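**Retrosynthetic overview**
- The route rests on the carbocycle C5–C6–C7–C8–C9–C10: oxygen at C6 and C8 (1,3) faces the vicinal C5 (isopropenyl) / C10 (methyl, vinyl) pair, and the cis C10-methyl / C5-C4 relation is the E geometry of a C5=C10 enone.
- C9–C10 and C5–C6 are made together by [4+2] of 1-methoxy-3-silyloxydiene 5 with (E)-enone 4, giving cyclohexenone 7 (the carbocycle, formed first); 4 comes from hydroxyacetone by silylation and Wittig reaction.
- Acetyl becomes isopropenyl (enone masked by Luche reduction, Ti-type methylenation), CH2OSi becomes vinyl (oxidation, Wittig); the enone is transposed to the C6 allylic alcohol by epoxidation and Wharton reaction.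
- The lactone ring (second ring) is closed through C7–C11 by 5-exo radical cyclisation of a C6–O bromoacetal onto C7=C8 with O2 capture at C8; the acetal is then oxidised to the lactone.
- C11–OH is set by convex-face enolate hydroxylation; C8 is acetylated and C11 angeloylated last.

Key step: step 3

Remark: C8 in 8–10 and the acetal/C11 centres in 16–20 are carried as epimer mixtures (all erased later); the catalyst antipode in step 3 is written from the enone binding model and is exchanged for its mirror image if the opposite sense is found.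

**Step 1**
Reactants: 1 hydroxyacetone
Product: 2 1-[tert-butyl(diphenyl)silyl]oxypropan-2-one
Conditions: TBDPSCl, imidazole, CH2Cl2, 0 °C → rt
Reagents that add atoms: tert-butyl(chloro)diphenylsilane, CC(C)(C)[Si](Cl)(c1ccccc1)c1ccccc1
Why: Imidazole-promoted O-silylation of the primary alcohol; TBDPS is chosen so that the ether survives the cationic Lewis acid and acidic work-up of step 3.

**Step 2**
Reactants: 2 1-[tert-butyl(diphenyl)silyl]oxypropan-2-one; 3 1-(triphenylphosphoranylidene)propan-2-one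
Product: 4 (E)-5-[tert-butyl(diphenyl)silyl]oxy-4-methylpent-3-en-2-one
Conditions: toluene, PhCO2H (10 mol %), reflux, 48 h; chromatographic removal of the Z isomer
Reagents that add atoms: none
Why: Wittig olefination of an α-alkoxy-activated ketone with a stabilised keto ylide should place the acyl group trans to the larger CH2OSi arm (E), which is the geometry that encodes the cis C10-methyl/C5-acetyl relation.

**Step 3**
Reactants: 4 (E)-5-[tert-butyl(diphenyl)silyl]oxy-4-methylpent-3-en-2-one; 5 (E)-1-methoxy-3-(trimethylsilyloxy)buta-1,3-diene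
Product: 7 (4S,5S)-4-acetyl-5-[[tert-butyl(diphenyl)silyl]oxymethyl]-5-methylcyclohex-2-en-1-one, via silyl enol ether cycloadduct 6 (not isolated)
Conditions: i) (S)-B-(o-tolyl)-diphenylprolinol oxazaborolidine·HNTf2 (20 mol %), 5 (3 equiv), CH2Cl2, −78 → −40 °C, 48 h; ii) TFA (cat.), wet THF, 0 °C, short
Reagents that add atoms: none
Why: The cationic boron Lewis acid binds the acetyl oxygen of 4 and the diene adds in a strongly asynchronous [4+2]: its nucleophilic CH2 terminus (C9) bonds to the enone β-carbon C10 and the methoxy-bearing terminus (C6) then bonds to C5, giving 6, from which acid eliminates methanol and hydrolyses the silyl enol ether to the C8 enone. The closest known reaction type is the chiral-Lewis-acid Diels–Alder reaction of 1-alkoxy-3-silyloxydienes with α,β-unsaturated ketones. The carbocycle is closed by intermolecular cycloaddition, suprafacial on both partners (in the stepwise limit a 6-(enolexo)-exo-trig closure of the boron enolate on the oxocarbenium carbon). The C10 quaternary centre is set by the catalyst, which must expose the Cα-Si/Cβ-Si face of 4, and C5 follows from the E geometry, so acetyl and methyl end cis. The regiochemistry needed (C9 to C10) is secured by the polarisation of both partners. The β,β-disubstituted enone is a sluggish dienophile, which is why the strongly activating cationic catalyst, excess diene and long reaction time are used, and 7 is carried on at once because C5–H is a vinylogous β-diketone proton.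

**Step 4**
Reactants: 7 (4S,5S)-4-acetyl-5-[[tert-butyl(diphenyl)silyl]oxymethyl]-5-methylcyclohex-2-en-1-one
Product: 8 1-[(1S,6S)-6-[[tert-butyl(diphenyl)silyl]oxymethyl]-4-hydroxy-6-methylcyclohex-2-en-1-yl]ethanone (C4 epimers)
Conditions: NaBH4, CeCl3·7H2O, MeOH, −78 °C
Reagents that add atoms: none
Why: Luche reduction should reduce the conjugated C8 carbonyl 1,2 in preference to the hindered non-conjugated methyl ketone; this masks the enone and removes the acidity of C5–H before methylenation (the C8 carbinol configuration is irrelevant, it is re-oxidised in step 7).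

**Step 5**
Reactants: 8 1-[(1S,6S)-6-[[tert-butyl(diphenyl)silyl]oxymethyl]-4-hydroxy-6-methylcyclohex-2-en-1-yl]ethanone
Product: 9 (4R,5S)-5-[[tert-butyl(diphenyl)silyl]oxymethyl]-5-methyl-4-(prop-1-en-2-yl)cyclohex-2-en-1-ol (C1 epimers)
Conditions: Zn, CH2Br2, TiCl4, THF (pre-formed reagent, excess); CH2Cl2, 0 °C → rt
Reagents that add atoms: dibromomethane, BrCBr
Why: Takai–Lombardo methylenation uses a non-basic gem-dimetallic reagent, so the hindered, enolisable β,γ-unsaturated methyl ketone should be converted without C5 epimerisation or double-bond migration, and the free hydroxyl is tolerated.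

**Step 6**
Reactants: 9 (4R,5S)-5-[[tert-butyl(diphenyl)silyl]oxymethyl]-5-methyl-4-(prop-1-en-2-yl)cyclohex-2-en-1-ol
Product: 10 (4R,5S)-5-(hydroxymethyl)-5-methyl-4-(prop-1-en-2-yl)cyclohex-2-en-1-ol (C1 epimers)
Conditions: TBAF, THF, rt → 40 °C
Reagents that add atoms: none
Why: Fluoride-driven cleavage of the neopentyl silyl ether; nothing else in the molecule is fluoride- or base-sensitive.

**Step 7**
Reactants: 10 (4R,5S)-5-(hydroxymethyl)-5-methyl-4-(prop-1-en-2-yl)cyclohex-2-en-1-ol
Product: 11 (1S,2R)-1-methyl-5-oxo-2-(prop-1-en-2-yl)cyclohex-3-ene-1-carbaldehyde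
Conditions: Dess–Martin periodinane (2.5 equiv), NaHCO3, CH2Cl2, 0 °C → rt
Reagents that add atoms: none
Why: Buffered Dess–Martin oxidation takes both alcohols up in one operation (allylic alcohol to the enone, both C8 epimers converging; neopentyl alcohol to the aldehyde on the quaternary C10) under neutral conditions that leave C5 untouched.

**Step 8**
Reactants: 11 (1S,2R)-1-methyl-5-oxo-2-(prop-1-en-2-yl)cyclohex-3-ene-1-carbaldehyde
Product: 12 (4R,5R)-5-ethenyl-5-methyl-4-(prop-1-en-2-yl)cyclohex-2-en-1-one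
Conditions: Ph3PCH3Br, KHMDS (1.05 equiv ylide), THF, −78 → −20 °C
Reagents that add atoms: methyltriphenylphosphonium bromide, C[P+](c1ccccc1)(c1ccccc1)c1ccccc1.[Br-]
Why: Wittig methylenation is chemoselective for the aldehyde over the conjugated ketone at low temperature with one equivalent of ylide, which installs the C10 vinyl group.

**Step 9**
Reactants: 12 (4R,5R)-5-ethenyl-5-methyl-4-(prop-1-en-2-yl)cyclohex-2-en-1-one
Product: 13 (1S,4R,5R,6S)-4-ethenyl-4-methyl-5-(prop-1-en-2-yl)-7-oxabicyclo[4.1.0]heptan-2-one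
Conditions: 30 % H2O2, NaOH (0.2 equiv), MeOH, −10 → 0 °C
Reagents that add atoms: hydrogen peroxide, OO
Why: Weitz–Scheffer epoxidation touches only the electron-poor C6=C7 bond; hydroperoxide should add to C6 anti to the adjacent C5 isopropenyl group and to the axial C10 methyl, so the epoxide oxygen (the future C6–O) lies trans to isopropenyl.

**Step 10**
Reactants: 13 (1S,4R,5R,6S)-4-ethenyl-4-methyl-5-(prop-1-en-2-yl)-7-oxabicyclo[4.1.0]heptan-2-one
Product: 15 (1R,5R,6R)-5-ethenyl-5-methyl-6-(prop-1-en-2-yl)cyclohex-2-en-1-ol, via epoxy hydrazone 14 (not isolated)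
Conditions: N2H4·H2O (3 equiv), AcOH (cat.), MeOH, 0 °C → rt, under argon
Reagents that add atoms: none
Why: Wharton transposition: the epoxy hydrazone opens to an allylic diazene that loses N2, giving the C6 allylic alcohol and the C7=C8 alkene; the C6–O bond is not broken, so the configuration from step 9 is kept.

**Step 11**
Reactants: 15 (1R,5R,6R)-5-ethenyl-5-methyl-6-(prop-1-en-2-yl)cyclohex-2-en-1-ol
Product: 16 (3R,4R,5R)-3-(2-bromo-1-ethoxypropoxy)-5-ethenyl-5-methyl-4-(prop-1-en-2-yl)cyclohex-1-ene (side-chain diastereomers)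
Conditions: ethyl prop-1-enyl ether (4 equiv), NBS, CH2Cl2, −40 → 0 °C
Reagents that add atoms: ethyl prop-1-enyl ether, CC=COCC; N-bromosuccinimide, O=C1CCC(=O)N1Br
Why: Bromoacetalisation (Ueno–Stork precursor): NBS attacks the enol ether, by far the most electron-rich alkene present, and the C6 alcohol traps the oxocarbenium ion, tethering the future C11/C12 unit to O6.

**Step 12**
Reactants: 16 (3R,4R,5R)-3-(2-bromo-1-ethoxypropoxy)-5-ethenyl-5-methyl-4-(prop-1-en-2-yl)cyclohex-1-ene
Product: 18 (3aR,4S,6R,7R,7aS)-2-ethoxy-6-ethenyl-3,6-dimethyl-7-(prop-1-en-2-yl)octahydro-1-benzofuran-4-ol (C2/C3 epimers), via C4 hydroperoxide 17 (not isolated)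
Conditions: i) Bu3SnH (syringe pump), Et3B (cat.), slow stream of dry air, toluene (0.01 M), rt; ii) PPh3
Reagents that add atoms: dioxygen, O=O
Why: Ueno–Stork 5-exo-trig radical cyclisation with oxygen capture (hydroxylative radical cyclisation): the O6 tether forces C7–C11 to form on the face of C6–O (cis ring fusion), O2 should then add to the C8 radical on the convex face anti to the new C7–C11 bond (C8–O trans to C11), and PPh3 reduces the hydroperoxide; a low O2 concentration lets ring closure precede capture.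

**Step 13**
Reactants: 18 (3aR,4S,6R,7R,7aS)-2-ethoxy-6-ethenyl-3,6-dimethyl-7-(prop-1-en-2-yl)octahydro-1-benzofuran-4-ol
Product: 19 (3aR,4S,6R,7R,7aS)-6-ethenyl-3,6-dimethyl-7-(prop-1-en-2-yl)octahydro-1-benzofuran-2,4-diol (C2/C3 epimers)
Conditions: 1 N HCl, THF, rt
Reagents that add atoms: water, O
Why: Mild acid hydrolysis of the mixed cyclic acetal to the lactol; dilute acid at room temperature should spare the 1,1-disubstituted alkene, and the trans C8–OH cannot form a bridged acetal.

**Step 14**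
Reactants: 19 (3aR,4S,6R,7R,7aS)-6-ethenyl-3,6-dimethyl-7-(prop-1-en-2-yl)octahydro-1-benzofuran-2,4-diol
Product: 20 (3aR,4S,6R,7R,7aS)-6-ethenyl-4-hydroxy-3,6-dimethyl-7-(prop-1-en-2-yl)hexahydro-1-benzofuran-2(3H)-one (C3 epimers)
Conditions: TEMPO (10 mol %), PhI(OAc)2 (1.1 equiv), CH2Cl2, rt
Reagents that add atoms: none
Why: Oxoammonium oxidation takes the lactol to the γ-lactone much faster than it oxidises the hindered secondary C8 alcohol, which is flanked by the ring fusion and syn to the C10 methyl.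

**Step 15**
Reactants: 20 (3aR,4S,6R,7R,7aS)-6-ethenyl-4-hydroxy-3,6-dimethyl-7-(prop-1-en-2-yl)hexahydro-1-benzofuran-2(3H)-one
Product: 22 (3S,3aR,4S,6R,7R,7aS)-6-ethenyl-3,4-dihydroxy-3,6-dimethyl-7-(prop-1-en-2-yl)hexahydro-1-benzofuran-2(3H)-one, via dilithium alkoxide enolate 21 (not isolated)
Conditions: LDA (2.3 equiv), THF, −78 → −40 °C; then 3-phenyl-2-(phenylsulfonyl)oxaziridine, −78 °C
Reagents that add atoms: 3-phenyl-2-(phenylsulfonyl)oxaziridine, O=S(=O)(c1ccccc1)N1OC1c1ccccc1
Why: Davis hydroxylation of the lactone enolate, with the C8 hydroxyl protected as its alkoxide; both C11 epimers give the same enolate and the oxidant should attack the convex face of the cis-fused bicycle (cis to H7, trans to C8), which sets C11 with OH exo and methyl endo.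

**Step 16**
Reactants: 22 (3S,3aR,4S,6R,7R,7aS)-6-ethenyl-3,4-dihydroxy-3,6-dimethyl-7-(prop-1-en-2-yl)hexahydro-1-benzofuran-2(3H)-one
Product: 23 (3S,3aR,4S,6R,7R,7aS)-6-ethenyl-3-hydroxy-3,6-dimethyl-2-oxo-7-(prop-1-en-2-yl)octahydro-1-benzofuran-4-yl acetate
Conditions: Ac2O (1.5 equiv), pyridine, DMAP (cat.), CH2Cl2, 0 °C → rt
Reagents that add atoms: acetic anhydride, CC(=O)OC(C)=O
Why: Acylation should be selective for the secondary C8 alcohol over the tertiary α-hydroxy-lactone alcohol, which is both more hindered and less nucleophilic.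

**Step 17**
Reactants: 23 (3S,3aR,4S,6R,7R,7aS)-6-ethenyl-3-hydroxy-3,6-dimethyl-2-oxo-7-(prop-1-en-2-yl)octahydro-1-benzofuran-4-yl acetate
Product: 25 (3S,3aR,4S,6R,7R,7aS)-4-acetyloxy-6-ethenyl-3,6-dimethyl-2-oxo-7-(prop-1-en-2-yl)octahydro-1-benzofuran-3-yl (Z)-2-methylbut-2-enoate, via lithium alkoxide 24 (not isolated)
Conditions: LiHMDS (1.05 equiv), THF, −78 °C; then angelic anhydride, −78 → 0 °C
Reagents that add atoms: (Z)-2-methylbut-2-enoic anhydride, C/C=C(/C)C(=O)OC(=O)/C(C)=C\C
Why: O-Acylation of the pre-formed tertiary lithium alkoxide with the symmetric anhydride at low temperature needs no nucleophilic catalyst, which is what normally isomerises angelate to tiglate; the C8 acetate lies trans to the C11 oxygen across the lactone ring, so acyl migration is geometrically disfavoured.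

**Compound list**
1 | hydroxyacetone | CC(=O)CO | starting material
2 | 1-[tert-butyl(diphenyl)silyl]oxypropan-2-one | CC(=O)CO[Si](c1ccccc1)(c1ccccc1)C(C)(C)C | intermediate
3 | 1-(triphenylphosphoranylidene)propan-2-one | CC(=O)C=P(c1ccccc1)(c1ccccc1)c1ccccc1 | starting material
4 | (E)-5-[tert-butyl(diphenyl)silyl]oxy-4-methylpent-3-en-2-one | CC(=O)/C=C(\C)CO[Si](c1ccccc1)(c1ccccc1)C(C)(C)C | intermediate
5 | (E)-1-methoxy-3-(trimethylsilyloxy)buta-1,3-diene | CO/C=C/C(=C)O[Si](C)(C)C | starting material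
6 | 1-[(1R,6S)-6-[[tert-butyl(diphenyl)silyl]oxymethyl]-2-methoxy-6-methyl-4-(trimethylsilyloxy)cyclohex-3-en-1-yl]ethanone (C2 epimers) | CC(C)(C)[Si](c1ccccc1)(c1ccccc1)OC[C@@]1(C)CC(O[Si](C)(C)C)=CC(OC)[C@@H]1C(C)=O | intermediate
7 | (4S,5S)-4-acetyl-5-[[tert-butyl(diphenyl)silyl]oxymethyl]-5-methylcyclohex-2-en-1-one | CC(C)(C)[Si](c1ccccc1)(c1ccccc1)OC[C@@]1(C)CC(=O)C=C[C@@H]1C(C)=O | intermediate
8 | 1-[(1S,6S)-6-[[tert-butyl(diphenyl)silyl]oxymethyl]-4-hydroxy-6-methylcyclohex-2-en-1-yl]ethanone (C4 epimers) | CC(C)(C)[Si](c1ccccc1)(c1ccccc1)OC[C@@]1(C)CC(O)C=C[C@@H]1C(C)=O | intermediate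
9 | (4R,5S)-5-[[tert-butyl(diphenyl)silyl]oxymethyl]-5-methyl-4-(prop-1-en-2-yl)cyclohex-2-en-1-ol (C1 epimers) | CC(C)(C)[Si](c1ccccc1)(c1ccccc1)OC[C@@]1(C)CC(O)C=C[C@@H]1C(C)=C | intermediate
10 | (4R,5S)-5-(hydroxymethyl)-5-methyl-4-(prop-1-en-2-yl)cyclohex-2-en-1-ol (C1 epimers) | OC[C@@]1(C)CC(O)C=C[C@@H]1C(C)=C | intermediate
11 | (1S,2R)-1-methyl-5-oxo-2-(prop-1-en-2-yl)cyclohex-3-ene-1-carbaldehyde | O=C[C@@]1(C)CC(=O)C=C[C@@H]1C(C)=C | intermediate
12 | (4R,5R)-5-ethenyl-5-methyl-4-(prop-1-en-2-yl)cyclohex-2-en-1-one | C=C[C@@]1(C)CC(=O)C=C[C@@H]1C(=C)C | intermediate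
13 | (1S,4R,5R,6S)-4-ethenyl-4-methyl-5-(prop-1-en-2-yl)-7-oxabicyclo[4.1.0]heptan-2-one | C=C[C@@]1(C)CC(=O)[C@H]2O[C@H]2[C@@H]1C(=C)C | intermediate
14 | hydrazone of 13 at the ring carbonyl (ring configuration unchanged) | C=C[C@@]1(C)CC(=NN)[C@H]2O[C@H]2[C@@H]1C(=C)C | intermediate
15 | (1R,5R,6R)-5-ethenyl-5-methyl-6-(prop-1-en-2-yl)cyclohex-2-en-1-ol | C=C[C@@]1(C)CC=C[C@@H](O)[C@@H]1C(=C)C | intermediate
16 | (3R,4R,5R)-3-(2-bromo-1-ethoxypropoxy)-5-ethenyl-5-methyl-4-(prop-1-en-2-yl)cyclohex-1-ene (side-chain diastereomers) | C=C[C@@]1(C)CC=C[C@@H](OC(OCC)C(C)Br)[C@@H]1C(=C)C | intermediate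
17 | C4 hydroperoxide corresponding to 18 (same ring configuration) | C=C[C@@]1(C)C[C@H](OO)[C@@H]2[C@@H](OC(OCC)C2C)[C@@H]1C(=C)C | intermediate
18 | (3aR,4S,6R,7R,7aS)-2-ethoxy-6-ethenyl-3,6-dimethyl-7-(prop-1-en-2-yl)octahydro-1-benzofuran-4-ol (C2/C3 epimers) | C=C[C@@]1(C)C[C@H](O)[C@@H]2[C@@H](OC(OCC)C2C)[C@@H]1C(=C)C | intermediate
19 | (3aR,4S,6R,7R,7aS)-6-ethenyl-3,6-dimethyl-7-(prop-1-en-2-yl)octahydro-1-benzofuran-2,4-diol (C2/C3 epimers) | C=C[C@@]1(C)C[C@H](O)[C@@H]2[C@@H](OC(O)C2C)[C@@H]1C(=C)C | intermediate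
20 | (3aR,4S,6R,7R,7aS)-6-ethenyl-4-hydroxy-3,6-dimethyl-7-(prop-1-en-2-yl)hexahydro-1-benzofuran-2(3H)-one (C3 epimers) | C=C[C@@]1(C)C[C@H](O)[C@@H]2[C@@H](OC(=O)C2C)[C@@H]1C(=C)C | intermediate
21 | dilithium C4-alkoxide / lactone enolate of 20 | [Li+].[Li+].C=C[C@@]1(C)C[C@H]([O-])[C@@H]2[C@@H](OC([O-])=C2C)[C@@H]1C(=C)C | intermediate
22 | (3S,3aR,4S,6R,7R,7aS)-6-ethenyl-3,4-dihydroxy-3,6-dimethyl-7-(prop-1-en-2-yl)hexahydro-1-benzofuran-2(3H)-one | C=C[C@@]1(C)C[C@H](O)[C@@H]2[C@@H](OC(=O)[C@@]2(C)O)[C@@H]1C(=C)C | intermediate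
23 | (3S,3aR,4S,6R,7R,7aS)-6-ethenyl-3-hydroxy-3,6-dimethyl-2-oxo-7-(prop-1-en-2-yl)octahydro-1-benzofuran-4-yl acetate | C=C[C@@]1(C)C[C@H](OC(C)=O)[C@@H]2[C@@H](OC(=O)[C@@]2(C)O)[C@@H]1C(=C)C | intermediate
24 | lithium C3-alkoxide of 23 | [Li+].C=C[C@@]1(C)C[C@H](OC(C)=O)[C@@H]2[C@@H](OC(=O)[C@@]2(C)[O-])[C@@H]1C(=C)C | intermediate
25 | (3S,3aR,4S,6R,7R,7aS)-4-acetyloxy-6-ethenyl-3,6-dimethyl-2-oxo-7-(prop-1-en-2-yl)octahydro-1-benzofuran-3-yl (Z)-2-methylbut-2-enoate (CNP0140071.1) | C=C[C@@]1(C)C[C@H](OC(C)=O)[C@@H]2[C@@H](OC(=O)[C@@]2(C)OC(=O)/C(C)=C\C)[C@@H]1C(=C)C | target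

**Step count and risks**
Total steps: 17. Longest linear sequence: 17 steps (1 → 25).

Steps most likely to fail:

1. Step 3 (key step). The β,β-disubstituted enone may add too slowly. Silyl transfer from the diene to triflimide may create an achiral silyl Lewis acid that carries a racemic background reaction. The acid-sensitive diene may be consumed before it adds.
   Fallback, from 4 back to 7: face control is moved from the catalyst to a chiral auxiliary on a more reactive diene. 4-Methoxybut-3-en-2-one is condensed with (2R,5R)-2,5-diphenylpyrrolidine to the vinylogous amide (E)-4-[(2R,5R)-2,5-diphenylpyrrolidin-1-yl]but-3-en-2-one F1. KHMDS/TBSCl converts it into the 1-amino-3-silyloxydiene (2R,5R)-1-[(1E)-3-(tert-butyldimethylsilyloxy)buta-1,3-dienyl]-2,5-diphenylpyrrolidine F2. This much more nucleophilic diene should add to 4 thermally (toluene, 80–110 °C, or 10–12 kbar) without any Lewis acid, to give the amino silyl enol ether cycloadduct F3. Aqueous TFA in THF then eliminates the amine and unmasks enone 7. The auxiliary antipode is chosen to match the required face.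

2. Step 12. Oxygen is a small trap and the wanted face of the C8 radical is syn to the axial C10 methyl, so capture may occur on both faces. O2 may also intercept the C11 radical before ring closure.
   Fallback, from 16 back to 18: radical face control is replaced by SN2 inversion. The same cyclisation is run and the C4 epimer (3aR,4R,6R,7R,7aS)-2-ethoxy-6-ethenyl-3,6-dimethyl-7-(prop-1-en-2-yl)octahydro-1-benzofuran-4-ol F4 is separated. It is inverted under Mitsunobu conditions (4-nitrobenzoic acid, DIAD, PPh3, toluene) to the (4S) 4-nitrobenzoate of 18 F5. K2CO3 in MeOH then releases 18.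

3. Step 17. The tertiary α-hydroxy-lactone alkoxide may acylate slowly. The angelate may isomerise to the tiglate under the basic conditions. Base may also attack the C8 acetate.
   Fallback, from 23 back to 25: the Z-alkene is built on the ester instead of being transferred. 23 is esterified with 2-[bis(2,2,2-trifluoroethoxy)phosphoryl]propanoic acid (DCC, DMAP cat., via the phosphonoketene, which acylates hindered alcohols) to the phosphonopropanoate of 23 F6. Still–Gennari olefination with acetaldehyde (KHMDS, 18-crown-6, THF, −78 °C) should then give the Z-trisubstituted ester 25; the phosphonate proton is far more acidic than the acetate.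

**Further compounds**
F1 | step 3 | (E)-4-[(2R,5R)-2,5-diphenylpyrrolidin-1-yl]but-3-en-2-one | CC(=O)/C=C/N1[C@@H](c2ccccc2)CC[C@@H]1c1ccccc1
F2 | step 3 | (2R,5R)-1-[(1E)-3-(tert-butyldimethylsilyloxy)buta-1,3-dienyl]-2,5-diphenylpyrrolidine | C=C(O[Si](C)(C)C(C)(C)C)/C=C/N1[C@@H](c2ccccc2)CC[C@@H]1c1ccccc1
F3 | step 3 | 1-[(1R,6S)-4-(tert-butyldimethylsilyloxy)-6-[[tert-butyl(diphenyl)silyl]oxymethyl]-2-[(2R,5R)-2,5-diphenylpyrrolidin-1-yl]-6-methylcyclohex-3-en-1-yl]ethanone (C2 not assigned) | CC(C)(C)[Si](c1ccccc1)(c1ccccc1)OC[C@@]1(C)CC(O[Si](C)(C)C(C)(C)C)=CC(N2[C@@H](c3ccccc3)CC[C@@H]2c2ccccc2)[C@@H]1C(C)=O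
F4 | step 12 | (3aR,4R,6R,7R,7aS)-2-ethoxy-6-ethenyl-3,6-dimethyl-7-(prop-1-en-2-yl)octahydro-1-benzofuran-4-ol (C2/C3 epimers) | C=C[C@@]1(C)C[C@@H](O)[C@@H]2[C@@H](OC(OCC)C2C)[C@@H]1C(=C)C
F5 | step 12 | (3aR,4S,6R,7R,7aS)-2-ethoxy-6-ethenyl-3,6-dimethyl-7-(prop-1-en-2-yl)octahydro-1-benzofuran-4-yl 4-nitrobenzoate (C2/C3 epimers) | C=C[C@@]1(C)C[C@H](OC(=O)c3ccc(cc3)[N+](=O)[O-])[C@@H]2[C@@H](OC(OCC)C2C)[C@@H]1C(=C)C
F6 | step 17 | (3S,3aR,4S,6R,7R,7aS)-4-acetyloxy-6-ethenyl-3,6-dimethyl-2-oxo-7-(prop-1-en-2-yl)octahydro-1-benzofuran-3-yl 2-[bis(2,2,2-trifluoroethoxy)phosphoryl]propanoate | C=C[C@@]1(C)C[C@H](OC(C)=O)[C@@H]2[C@@H](OC(=O)[C@@]2(C)OC(=O)C(C)P(=O)(OCC(F)(F)F)OCC(F)(F)F)[C@@H]1C(=C)C
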